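**Retrosynthetic overview**

1. Target 24 ⇐ CBS reduction of ring A enone 23 ⇐ methyl addition at C7 ⇐ vinylogous (1,6) Mukaiyama–Michael union of enol silane 10 (fragment 1) with dienone 20 (fragment 2).
2. 10 ⇐ one-carbon ring expansion of cyclopentanone 7 (carbenoid 1,2-shift of the quaternary carbon), which builds the six-membered ring and its enolate regiospecifically.
3. 7 ⇐ Markovnikov oxymercuration (oxepane C2–O bond) of ketol 5 ⇐ desymmetrising transfer hydrogenation of dione 4 ⇐ alkenylzinc addition to aldehyde 3 ⇐ dione 1 + acrolein 2.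
4. 20 ⇐ Stork–Danheiser vinylation of vinylogous ester 18 ⇐ Wacker/Wittig chain extension of 16 ⇐ decarboxylative asymmetric allylation ⇐ cyclohexane-1,3-dione 11.
5. Ring order: oxepane closed on the cyclopentane of 1 (step 4), then the cyclohexane by ring expansion (step 5); ring A comes from 11; the halves are joined last.

Assumption: the SMILES is taken literally, i.e. a cis-fused oxepane–cyclohexane (3S,5aS,6S,7R,9aR; benzo[b]oxepine locants) linked to a (3R,6S)-cyclohexenol (ring A).

**Fragment 1 (oxepane–carbocycle)**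

Step 1
Reactants: 1 2-methylcyclopentane-1,3-dione; 2 acrolein
Product: 3 3-(1-methyl-2,5-dioxocyclopentyl)propanal
Conditions: H2O, 23 °C, 24 h
Reagents that add atoms: none
Why: The acidic 2-methyl-1,3-dione adds to acrolein in water without catalyst to give the (still prochiral) quaternary carbon; Michael addition.

Step 2
Reactants: 3 3-(1-methyl-2,5-dioxocyclopentyl)propanal
Product: 4 2-[(3S)-3-hydroxy-4-methylpent-4-en-1-yl]-2-methylcyclopentane-1,3-dione
Conditions: Zn(C(CH3)=CH2)2 (from CH2=C(CH3)MgBr + ZnCl2, 1,4-dioxane), (+)-MIB (5 mol%), toluene, 0 °C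
Reagents that add atoms: isopropenylmagnesium bromide, CC(=C)[Mg]Br
Why: Amino-alcohol-catalysed alkenylzinc addition is aldehyde-selective (the ketones stay untouched) and (+)-MIB delivers the isopropenyl group to the Re face, setting the future C3 carbinol as S; catalytic asymmetric organozinc addition.

Step 3
Reactants: 4 2-[(3S)-3-hydroxy-4-methylpent-4-en-1-yl]-2-methylcyclopentane-1,3-dione
Product: 5 (2R,3R)-3-hydroxy-2-[(3S)-3-hydroxy-4-methylpent-4-en-1-yl]-2-methylcyclopentan-1-one
Conditions: RuCl[(R,R)-TsDPEN](p-cymene) (1 mol%), HCO2H/Et3N (5:2), CH2Cl2, 25 °C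
Reagents that add atoms: none
Why: The (R,R) catalyst reduces one diastereotopic carbonyl with hydride entering anti to the larger side chain, so the quaternary carbon (R) and the carbinol (R, OH cis to the chain) are set together; Noyori asymmetric transfer hydrogenation (desymmetrisation).

Step 4
Reactants: 5 (2R,3R)-3-hydroxy-2-[(3S)-3-hydroxy-4-methylpent-4-en-1-yl]-2-methylcyclopentan-1-one
Product: 7 (3S,5aR,8aR)-3-hydroxy-2,2,5a-trimethyloctahydro-6H-cyclopenta[b]oxepin-6-one, via organomercurial 6 (not isolated)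
Conditions: Hg(O2CCF3)2, CH2Cl2, −20 → 0 °C; then n-Bu3SnH, THF, 0 °C
Reagents that add atoms: none
Why: Mercuration of the 1,1-disubstituted alkene is strictly Markovnikov, so the ring hydroxyl (held cis to the chain) closes the tertiary C2–O bond of the oxepane and tin hydride then gives the gem-dimethyl group, with no stereocentre changed and the cis fusion inherited from step 3; intramolecular oxymercuration–demercuration.

Step 5
Reactants: 7 (3S,5aR,8aR)-3-hydroxy-2,2,5a-trimethyloctahydro-6H-cyclopenta[b]oxepin-6-one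
Product: 10 (3S,5aS,9aR)-2,2,5a-trimethyl-3,7-bis(trimethylsilyloxy)-2,3,4,5,5a,8,9,9a-octahydrobenzo[b]oxepine, via dibromomethyl carbinolate 8 (not isolated), via ring-expanded lithium enolate 9 (not isolated)
Conditions: CH2Br2, lithium 2,2,6,6-tetramethylpiperidide (2.1 equiv), THF, −78 °C; n-BuLi (1.2 equiv), −78 → 0 °C; Me3SiCl, Et3N, −78 → 23 °C
Reagents that add atoms: dibromomethane, BrCBr; chlorotrimethylsilane, C[Si](C)(C)Cl
Why: Br/Li exchange on the dibromomethyl adduct gives a β-oxido carbenoid whose 1,2-alkyl shift (the more substituted, quaternary carbon migrates with retention) expands the cyclopentanone to the cyclohexanone enolate, formed only toward the new CH and trapped as the enol silane; carbenoid (Nozaki–Taguchi type) ring expansion.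

**Fragment 2 (ring A)**

Step 6
Reactants: 11 cyclohexane-1,3-dione
Product: 12 2-methylcyclohexane-1,3-dione
Conditions: MeI, NaOH, H2O/dioxane, 65 °C
Reagents that add atoms: iodomethane, CI
Why: The dione enolate is C-methylated at the doubly activated carbon; enolate alkylation.

Step 7
Reactants: 12 2-methylcyclohexane-1,3-dione
Product: 13 3-isobutoxy-2-methylcyclohex-2-en-1-one
Conditions: i-BuOH, TsOH (cat.), toluene, reflux (Dean–Stark)
Reagents that add atoms: 2-methylpropan-1-ol, CC(C)CO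
Why: Acid-catalysed enol etherification with azeotropic water removal; vinylogous ester formation.

Step 8
Reactants: 13 3-isobutoxy-2-methylcyclohex-2-en-1-one
Product: 14 3-isobutoxy-2,6-dimethylcyclohex-2-en-1-one (racemic)
Conditions: LiN(i-Pr)2, THF, −78 °C; MeI
Reagents that add atoms: iodomethane, CI
Why: Kinetic deprotonation of a vinylogous ester occurs at the α′ carbon, which is then methylated; enolate alkylation.

Step 9
Reactants: 14 3-isobutoxy-2,6-dimethylcyclohex-2-en-1-one (racemic)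
Product: 15 allyl 5-isobutoxy-2,6-dimethylcyclohexa-1,5-dien-1-yl carbonate
Conditions: LiN(i-Pr)2, THF, −78 °C; allyl chloroformate
Reagents that add atoms: allyl chloroformate, C=CCOC(=O)Cl
Why: The tetrasubstituted lithium enolate is acylated on oxygen by the chloroformate, erasing the racemic centre; enol carbonate formation.

Step 10
Reactants: 15 allyl 5-isobutoxy-2,6-dimethylcyclohexa-1,5-dien-1-yl carbonate
Product: 16 (R)-6-allyl-3-isobutoxy-2,6-dimethylcyclohex-2-en-1-one
Conditions: Pd2(dba)3 (2.5 mol%), (R)-t-BuPHOX (6.25 mol%), toluene, 25 °C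
Reagents that add atoms: none
Why: Zerovalent palladium ionises the allyl carbonate, CO2 is lost and the ligand-bound allylpalladium enolate recombines enantioselectively to give the α-quaternary centre (R here; the same spatial arrangement is S in the target); decarboxylative asymmetric allylic alkylation.

Step 11
Reactants: 16 (R)-6-allyl-3-isobutoxy-2,6-dimethylcyclohex-2-en-1-one
Product: 17 3-[(1R)-4-isobutoxy-1,3-dimethyl-2-oxocyclohex-3-en-1-yl]propanal
Conditions: PdCl2(PhCN)2 (12 mol%), CuCl2 (12 mol%), AgNO2 (6 mol%), O2 (1 atm), t-BuOH/MeNO2, 23 °C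
Reagents that add atoms: dioxygen, O=O
Why: The nitrite-modified system oxidises the terminal alkene at the terminal carbon to the aldehyde without touching the push–pull enol ether; aldehyde-selective Wacker oxidation.

Step 12
Reactants: 17 3-[(1R)-4-isobutoxy-1,3-dimethyl-2-oxocyclohex-3-en-1-yl]propanal
Product: 18 (S)-3-isobutoxy-2,6-dimethyl-6-(4-methylpent-3-en-1-yl)cyclohex-2-en-1-one
Conditions: i-PrPPh3I, n-BuLi, THF, −78 → 0 °C
Reagents that add atoms: isopropyltriphenylphosphonium iodide, CC(C)[P+](c1ccccc1)(c1ccccc1)c1ccccc1.[I-]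
Why: The non-stabilised ylide olefinates the aldehyde only (the vinylogous ester carbonyl is inert), completing the 4-methylpent-3-enyl chain; Wittig reaction.

Step 13
Reactants: 18 (S)-3-isobutoxy-2,6-dimethyl-6-(4-methylpent-3-en-1-yl)cyclohex-2-en-1-one
Product: 20 (S)-2,4-dimethyl-4-(4-methylpent-3-en-1-yl)-3-vinylcyclohex-2-en-1-one, via vinyl carbinol 19 (not isolated)
Conditions: CH2=CHMgBr, THF, 0 → 40 °C; then 1 M HCl, 0 °C
Reagents that add atoms: vinylmagnesium bromide, C=C[Mg]Br
Why: 1,2-Addition to the carbonyl next to the quaternary centre followed by acid-induced loss of isobutanol transposes the carbonyl and gives the cross-conjugated vinyl enone; Stork–Danheiser sequence.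

**Union and completion**

Step 14
Reactants: 10 (3S,5aS,9aR)-2,2,5a-trimethyl-3,7-bis(trimethylsilyloxy)-2,3,4,5,5a,8,9,9a-octahydrobenzo[b]oxepine; 20 (S)-2,4-dimethyl-4-(4-methylpent-3-en-1-yl)-3-vinylcyclohex-2-en-1-one
Product: 21 (3S,5aS,6S,9aR)-6-{2-[(6S)-2,6-dimethyl-6-(4-methylpent-3-en-1-yl)-3-(trimethylsilyloxy)cyclohex-2-en-1-ylidene]ethyl}-2,2,5a-trimethyl-3-(trimethylsilyloxy)octahydrobenzo[b]oxepin-7(2H)-one (E/Z mixture at the exocyclic alkene)
Conditions: Me3SiOTf (10 mol%), CH2Cl2, −78 °C; Et3N quench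
Reagents that add atoms: none
Why: Proposed new method: silyl-triflate-catalysed vinylogous (1,6) Mukaiyama–Michael addition, in which O-silylation of 20 gives a 1-siloxypentadienyl cation whose only unhindered electrophilic terminus is the vinyl CH2 (the 1,4-carbon is fully substituted and flanked by the quaternary centre), so the enol silane carbon of 10 bonds there and the silyl group relays to the ring A oxygen, leaving ring A masked as a silyl dienol ether; the enol silane reacts axially through the half-chair with the ring oxygen equatorial, anti to the pseudoaxial C5 methylene, which places the new chain cis to the C5a methyl (C6 = S); closest known reaction type: Mukaiyama–Michael 1,4-addition and Lewis-acid 1,6-addition of enol silanes to para-quinone methides.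

Step 15
Reactants: 21 the silyl dienol ether ketone from step 14
Product: 23 (3S,5aS,6S,7R,9aR)-6-{2-[(6S)-2,6-dimethyl-6-(4-methylpent-3-en-1-yl)-3-oxocyclohex-1-en-1-yl]ethyl}-2,2,5a,7-tetramethyldecahydrobenzo[b]oxepine-3,7-diol, via methyl carbinol bis-silyl ether 22 (not isolated)
Conditions: MeMgBr, CeCl3, THF, −78 °C; then 1 M HCl, THF, 0 °C
Reagents that add atoms: methylmagnesium bromide, C[Mg]Br
Why: The non-basic organocerium adds only to the ring ketone (ring A is masked), trans to the C6 side chain by equatorial attack because the syn-axial C5a methyl blocks the axial path, giving the 7R carbinol cis to the chain, and acid then unmasks the conjugated enone and the C3 hydroxyl; organocerium 1,2-addition and silyl ether hydrolysis.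

Step 16
Reactants: 23 the enone diol from step 15
Product: 24 target, (3S,5aS,6S,7R,9aR)-6-{2-[(3R,6S)-3-hydroxy-2,6-dimethyl-6-(4-methylpent-3-en-1-yl)cyclohex-1-en-1-yl]ethyl}-2,2,5a,7-tetramethyldecahydrobenzo[b]oxepine-3,7-diol
Conditions: (S)-Me-CBS (20 mol%), catecholborane (excess), toluene, −78 °C; then NaOH (aq), MeOH
Reagents that add atoms: none
Why: The oxazaborolidine treats the 2-methyl-alkenyl arm as the large group and delivers hydride under reagent control to give the R allylic alcohol regardless of the remote centres; Corey–Bakshi–Shibata reduction.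

**Compound list**

1 | 2-methylcyclopentane-1,3-dione | CC1C(=O)CCC1=O | starting material
2 | acrolein | C=CC=O | starting material
3 | 3-(1-methyl-2,5-dioxocyclopentyl)propanal | CC1(CCC=O)C(=O)CCC1=O | intermediate
4 | 2-[(3S)-3-hydroxy-4-methylpent-4-en-1-yl]-2-methylcyclopentane-1,3-dione | CC1(CC[C@H](O)C(C)=C)C(=O)CCC1=O | intermediate
5 | (2R,3R)-3-hydroxy-2-[(3S)-3-hydroxy-4-methylpent-4-en-1-yl]-2-methylcyclopentan-1-one | C[C@@]1(CC[C@H](O)C(C)=C)[C@H](O)CCC1=O | intermediate
6 | (3S,5aR,8aR)-3-hydroxy-2,5a-dimethyl-2-[(trifluoroacetoxymercurio)methyl]octahydro-6H-cyclopenta[b]oxepin-6-one (C2 epimers, not isolated) | C[C@@]12CC[C@H](O)C(C)(C[Hg]OC(=O)C(F)(F)F)O[C@@H]1CCC2=O | intermediate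
7 | (3S,5aR,8aR)-3-hydroxy-2,2,5a-trimethyloctahydro-6H-cyclopenta[b]oxepin-6-one | C[C@@]12CC[C@H](O)C(C)(C)O[C@@H]1CCC2=O | intermediate
8 | dilithium salt of the 6-(dibromomethyl)-3,6-diol derived from 7 (not isolated) | C[C@@]12CC[C@H](O[Li])C(C)(C)O[C@@H]1CCC2(O[Li])C(Br)Br | intermediate
9 | dilithium enolate-alkoxide of (3S,5aS,9aR)-3-hydroxy-2,2,5a-trimethyloctahydrobenzo[b]oxepin-7(2H)-one, enolate toward C6 (not isolated) | C=1[C@]2(C)CC[C@H](O[Li])C(C)(C)O[C@@H]2CCC=1O[Li] | intermediate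
10 | (3S,5aS,9aR)-2,2,5a-trimethyl-3,7-bis(trimethylsilyloxy)-2,3,4,5,5a,8,9,9a-octahydrobenzo[b]oxepine | C=1[C@]2(C)CC[C@H](O[Si](C)(C)C)C(C)(C)O[C@@H]2CCC=1O[Si](C)(C)C | intermediate
11 | cyclohexane-1,3-dione | O=C1CCCC(=O)C1 | starting material
12 | 2-methylcyclohexane-1,3-dione | CC1C(=O)CCCC1=O | intermediate
13 | 3-isobutoxy-2-methylcyclohex-2-en-1-one | CC1=C(OCC(C)C)CCCC1=O | intermediate
14 | 3-isobutoxy-2,6-dimethylcyclohex-2-en-1-one (racemic) | CC1CCC(OCC(C)C)=C(C)C1=O | intermediate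
15 | allyl 5-isobutoxy-2,6-dimethylcyclohexa-1,5-dien-1-yl carbonate | C=CCOC(=O)OC1=C(C)CCC(OCC(C)C)=C1C | intermediate
16 | (R)-6-allyl-3-isobutoxy-2,6-dimethylcyclohex-2-en-1-one | C=CC[C@@]1(C)CCC(OCC(C)C)=C(C)C1=O | intermediate
17 | 3-[(1R)-4-isobutoxy-1,3-dimethyl-2-oxocyclohex-3-en-1-yl]propanal | O=CCC[C@@]1(C)CCC(OCC(C)C)=C(C)C1=O | intermediate
18 | (S)-3-isobutoxy-2,6-dimethyl-6-(4-methylpent-3-en-1-yl)cyclohex-2-en-1-one | CC(C)=CCC[C@@]1(C)CCC(OCC(C)C)=C(C)C1=O | intermediate
19 | (6S)-3-isobutoxy-2,6-dimethyl-6-(4-methylpent-3-en-1-yl)-1-vinylcyclohex-2-en-1-ol (C1 epimers, formed as its magnesium alkoxide, not isolated) | CC(C)=CCC[C@@]1(C)CCC(OCC(C)C)=C(C)C1(O)C=C | intermediate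
20 | (S)-2,4-dimethyl-4-(4-methylpent-3-en-1-yl)-3-vinylcyclohex-2-en-1-one | CC(C)=CCC[C@@]1(C)CCC(=O)C(C)=C1C=C | intermediate
21 | (3S,5aS,6S,9aR)-6-{2-[(6S)-2,6-dimethyl-6-(4-methylpent-3-en-1-yl)-3-(trimethylsilyloxy)cyclohex-2-en-1-ylidene]ethyl}-2,2,5a-trimethyl-3-(trimethylsilyloxy)octahydrobenzo[b]oxepin-7(2H)-one | CC(C)=CCC[C@@]1(C)CCC(O[Si](C)(C)C)=C(C)C1=CC[C@H]1[C@]2(C)CC[C@H](O[Si](C)(C)C)C(C)(C)O[C@@H]2CCC1=O | intermediate
22 | (7R)-7-methyl-7-carbinol of 21, both silyl groups still in place (formed as its cerium alkoxide, not isolated) | CC(C)=CCC[C@@]1(C)CCC(O[Si](C)(C)C)=C(C)C1=CC[C@H]1[C@]2(C)CC[C@H](O[Si](C)(C)C)C(C)(C)O[C@@H]2CC[C@@]1(C)O | intermediate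
23 | (3S,5aS,6S,7R,9aR)-6-{2-[(6S)-2,6-dimethyl-6-(4-methylpent-3-en-1-yl)-3-oxocyclohex-1-en-1-yl]ethyl}-2,2,5a,7-tetramethyldecahydrobenzo[b]oxepine-3,7-diol | CC(C)=CCC[C@@]1(C)CCC(=O)C(C)=C1CC[C@H]1[C@]2(C)CC[C@H](O)C(C)(C)O[C@@H]2CC[C@@]1(C)O | intermediate
24 | (3S,5aS,6S,7R,9aR)-6-{2-[(3R,6S)-3-hydroxy-2,6-dimethyl-6-(4-methylpent-3-en-1-yl)cyclohex-1-en-1-yl]ethyl}-2,2,5a,7-tetramethyldecahydrobenzo[b]oxepine-3,7-diol (CNP0266779.3) | CC(C)=CCC[C@@]1(C)CC[C@@H](O)C(C)=C1CC[C@H]1[C@]2(C)CC[C@H](O)C(C)(C)O[C@@H]2CC[C@@]1(C)O | target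

**Step count**

Total: 16 steps (fragment 1: steps 1–5; fragment 2: steps 6–13; union and completion: steps 14–16). Longest linear sequence: 11 steps (6–13, then 14–16).

**Three steps most likely to fail, with fallbacks**

Step 14 (the proposed union) may fail through competing 1,4/1,2 addition, polymerisation of 20 or poor facial control at C6. The fallback uses known chemistry, sets out from 10 and comes back at 23. MeLi cleaves the enol silane to the lithium enolate, which is alkylated with allyl bromide under the same facial bias to give (3S,5aS,6S,9aR)-6-allyl-2,2,5a-trimethyl-3-(trimethylsilyloxy)octahydrobenzo[b]oxepin-7(2H)-one F7. MeMgBr/CeCl3 then gives the tertiary carbinol F8. Ozonolysis with NaBH4 work-up (silyl ether lost) gives the 6-(2-hydroxyethyl) triol F9, and I2/PPh3/imidazole at −20 °C gives the primary iodide F10. Lithium–iodine exchange with t-BuLi (excess, −78 °C) and addition of the alkyllithium to vinylogous ester 18, followed by 1 M HCl (Stork–Danheiser), gives 23. This costs four extra steps.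

Step 4 (seven-membered oxymercuration) may be slow relative to trifluoroacetate capture. The fallback sets out from 5 and comes back at 7. Hydroxyl-directed epoxidation of the isopropenyl group (VO(acac)2, t-BuOOH) gives the epoxy diol F1. Camphorsulfonic acid then lets the ring hydroxyl open the epoxide at its tertiary carbon, which is at once the exo and the Markovnikov position, to give the 2-(hydroxymethyl) oxepane F2. Primary-selective formation of the O-phenyl thionocarbonate F3 (PhOC(S)Cl, pyridine) and Barton–McCombie deoxygenation (n-Bu3SnH, AIBN, toluene, 90 °C) give 7.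

Step 5 (carbenoid ring expansion) may suffer from poor addition to the hindered ketone or wrong-carbon migration. The fallback sets out from 7 and comes back at 10. CH2=CHMgBr/CeCl3 gives the 6-vinyl carbinol F4, and VO(acac)2/t-BuOOH gives the oxiranyl carbinol F5. BF3·OEt2 (CH2Cl2, −78 °C) triggers the epoxide-opening semipinacol shift, in which the quaternary carbon migrates anti to the breaking C–O bond, to the ring-expanded 6-(hydroxymethyl) ketone F6. KH (THF, 0 °C) then Me3SiCl causes retro-aldol loss of formaldehyde and traps the same regiodefined enolate as 10.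

Further compounds
F1 | step 4 | (2R,3R)-3-hydroxy-2-[(3S)-3-hydroxy-3-(2-methyloxiran-2-yl)propyl]-2-methylcyclopentan-1-one (oxirane epimers) | C[C@@]1(CC[C@H](O)C2(C)CO2)[C@H](O)CCC1=O
F2 | step 4 | (3S,5aR,8aR)-3-hydroxy-2-(hydroxymethyl)-2,5a-dimethyloctahydro-6H-cyclopenta[b]oxepin-6-one (C2 epimers) | C[C@@]12CC[C@H](O)C(C)(CO)O[C@@H]1CCC2=O
F3 | step 4 | O-phenyl thionocarbonate of the primary alcohol of F2 | C[C@@]12CC[C@H](O)C(C)(COC(=S)Oc3ccccc3)O[C@@H]1CCC2=O
F4 | step 5 | (3S,5aR,8aR)-2,2,5a-trimethyl-6-vinyloctahydro-2H-cyclopenta[b]oxepine-3,6-diol (C6 epimers) | C[C@@]12CC[C@H](O)C(C)(C)O[C@@H]1CCC2(O)C=C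
F5 | step 5 | (3S,5aR,8aR)-2,2,5a-trimethyl-6-(oxiran-2-yl)octahydro-2H-cyclopenta[b]oxepine-3,6-diol | C[C@@]12CC[C@H](O)C(C)(C)O[C@@H]1CCC2(O)C3CO3
F6 | step 5 | (3S,5aS,9aR)-3-hydroxy-6-(hydroxymethyl)-2,2,5a-trimethyloctahydrobenzo[b]oxepin-7(2H)-one | OCC1[C@]2(C)CC[C@H](O)C(C)(C)O[C@@H]2CCC1=O
F7 | step 14 | (3S,5aS,6S,9aR)-6-allyl-2,2,5a-trimethyl-3-(trimethylsilyloxy)octahydrobenzo[b]oxepin-7(2H)-one | C=CC[C@H]1[C@]2(C)CC[C@H](O[Si](C)(C)C)C(C)(C)O[C@@H]2CCC1=O
F8 | step 14 | (3S,5aS,6S,7R,9aR)-6-allyl-2,2,5a,7-tetramethyl-3-(trimethylsilyloxy)decahydrobenzo[b]oxepin-7-ol | C=CC[C@H]1[C@]2(C)CC[C@H](O[Si](C)(C)C)C(C)(C)O[C@@H]2CC[C@@]1(C)O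
F9 | step 14 | (3S,5aS,6S,7R,9aR)-6-(2-hydroxyethyl)-2,2,5a,7-tetramethyldecahydrobenzo[b]oxepine-3,7-diol | OCC[C@H]1[C@]2(C)CC[C@H](O)C(C)(C)O[C@@H]2CC[C@@]1(C)O
F10 | step 14 | (3S,5aS,6S,7R,9aR)-6-(2-iodoethyl)-2,2,5a,7-tetramethyldecahydrobenzo[b]oxepine-3,7-diol | ICC[C@H]1[C@]2(C)CC[C@H](O)C(C)(C)O[C@@H]2CC[C@@]1(C)O
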